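(The runs were computed from invented constants; the scatter is artificial.)

Start with the easy step: add first product and substrate in each reading and see what falls short of 100. The last elm reading sums to 99.0%. The last birch reading falls 21 percentage points short, against a scatter of 2 points.

| flask | substrate | coupling partner | temperature | remark | time |
|---|---|---|---|---|---|
| elm | 0.32 M | 1.1 equiv | 0 °C | run made earlier |  |
| birch | 0.48 M | 1.1 equiv | 35 °C | run made earlier |  |
| north-east | 0.64 M | 1.10 equiv | 5 °C |  | 2.5 h |
| east | 0.64 M | 1.10 equiv | 65 °C |  | 2.5 h |
| south-west | 0.64 M | 1.10 equiv | 45 °C |  | 2.5 h |
| south-east | 0.64 M | 1.10 equiv | 25 °C |  | 2.5 h |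

elm run (percent of the substrate charged)

| time / h | first product / % | substrate / % |
|---|---|---|
| 0.250 | 0 | 101 |
| 0.833 | 6 | 96 |
| 1.33 | 7 | 92 |
| 2.00 | 15 | 84 |
| 3.00 | 17 | 82 |

birch run (percent of the substrate charged)

| time / min | first product / % | substrate / % |
|---|---|---|
| 3.00 | 13 | 85 |
| 12.0 | 32 | 53 |
| 20.0 | 37 | 40 |
| 25.0 | 47 | 43 |
| 40.0 | 46 | 33 |

(scatter of a reading: 2 percentage points)

- a reading or a percentage of first product counts all its forms, free or not

- which flask leads in amount of first product, in percent of the substrate charged ("all alike" within 1.5 percentage points) (north-east / east / south-west / south-east / all alike)
- how much first product is there at the end, in percent of the substrate charged: north-east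
- how much first product is there at the end, in percent of the substrate charged: east
- how much first product is there at the end, in percent of the substrate charged: south-west
- how much first product is there at the end, in percent of the substrate charged: south-east

Two chemists dispute these flasks. One holds a one-step view: reacted substrate is first product, 1.10 equiv of coupling partner covers the charge, and so east, the hottest flask, should lead. The other follows one molecule. Substrate takes a partner and becomes first product; then comes a fork, because that molecule can take a second partner.

The missing part over the reacted part, in the last 3 birch readings, gives 0.293. Call this the leak, the chance that a reacted substrate molecule has gone on past first product; it is a reading and carries the scatter.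

Each reacted molecule then costs one partner plus the leak, so the partner is the limiting reagent. At that leak it is spent when 85.1% of the substrate has reacted. My own reckoning therefore gives, for a flask that keeps the birch leak, 60.1% of first product at that point.

The forecast takes this second side but gives a lower number: “partner is essentially exhausted, and the ceiling is about 50% product”. It expects 34% in north-east, 49% in south-east, 48% in south-west and 46% in east, with south-east leading narrowly.

The flasks give 33.4% in north-east, 55.4% in south-east, 46.5% in south-west and 43.5% in east, so south-east leads. The one-step view loses at the top, yet it stands closest in north-east, the flask with the least bis adduct at the end, 7.08%, and with 57% of its partner still there.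

    crystals ⇌ first product, rate k1*(cs1 - [first product]) while solid is left; crystals form when [first product] > cs1 (solubility = 15.0 mM, k = 0.100 min⁻¹)
    coupling partner + first product → bis adduct (k = 0.100 L mol⁻¹ min⁻¹, Ea = 54.0 kJ mol⁻¹)
    substrate + coupling partner → first product (k = 0.0530 L mol⁻¹ min⁻¹, Ea = 72.0 kJ mol⁻¹)
    (constants at 25 °C)

The forecast's 49% for south-east corresponds to a leak of 0.384. In south-east, bis adduct over reacted substrate gives 0.291, close to the birch reading. Left until 25.0 h, south-east holds 60.7%, beside the 60.1% reckoned at the birch leak. The neighbour of north-east with 1.6 M of substrate still has 32% of its partner. Its leak is 0.215, so the partner used so far should have made 48.3%, and that flask holds 48.1% of first product.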